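**Strategy.** Everything rests on opening pyranone ring B at O1–C2 and at C3=C4. In the target, C4 bears ring C (3,4-dimethoxyphenyl) and is bonded to C4a of benzo ring A, while O1 sits on the neighbouring C8a; C4 and O1 are therefore the carbonyl carbon and the ortho-phenol oxygen of a 2-hydroxybenzophenone, and only C2 and C3 are missing. (Triphenylphosphoranylidene)ketene supplies both in one operation: it acylates the phenol, and the ester ylide so formed olefinates the diaryl ketone intramolecularly, closing the lactone. The precursor is 3-benzyloxy-2-hydroxy-4,6-dimethoxyphenyl 3,4-dimethoxyphenyl ketone, made by MOM-directed lithiation and Weinreb acylation; O8 stays benzylated until a final hydrogenolysis.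

Key step: step 6

Assumption: the target has no stereocentre, so no stereochemical control is needed; (triphenylphosphoranylidene)ketene is taken as the commercial, storable solid and handled under argon.

**Step 1**
Reactants: 1 2-hydroxy-4,6-dimethoxybenzaldehyde
Product: 2 2,4-dimethoxy-6-(methoxymethoxy)benzaldehyde
Conditions: NaH, THF/DMF, 0 °C; MOMCl, 0 °C → rt
Reagents that add atoms: chloromethyl methyl ether (MOMCl), COCCl
Why: Deprotonation with NaH breaks the OH···O=C chelate and the phenoxide is alkylated by the highly electrophilic chloromethyl ether (Williamson-type acetal ether formation), installing the group that later directs the metalation.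

**Step 2**
Reactants: 2 2,4-dimethoxy-6-(methoxymethoxy)benzaldehyde
Product: 4 2,4-dimethoxy-6-(methoxymethoxy)phenol, via aryl formate 3 (not isolated)
Conditions: mCPBA, CH2Cl2, 0 °C → rt; aq NaHCO3/Na2S2O3 wash; then K2CO3 (cat.), MeOH, rt
Reagents that add atoms: 3-chloroperoxybenzoic acid (mCPBA), O=C(OO)c1cccc(Cl)c1
Why: Baeyer–Villiger (Dakin-type) oxidation, in which the 2,4,6-trioxygenated aryl group migrates in preference to hydride to give formate 3, whose mild methanolysis should free the phenol at the future O8 position while the MOM acetal survives the weakly acidic peracid medium.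

**Step 3**
Reactants: 4 2,4-dimethoxy-6-(methoxymethoxy)phenol
Product: 5 2-(benzyloxy)-1,5-dimethoxy-3-(methoxymethoxy)benzene
Conditions: BnBr, K2CO3, DMF, rt
Reagents that add atoms: benzyl bromide, BrCc1ccccc1
Why: Williamson etherification of the phenoxide; benzyl is chosen for O8 because, unlike a silyl group, it cannot migrate to the adjacent O1 under the basic conditions of step 6, it tolerates n-BuLi and aqueous acid, and it is removed at the end under neutral conditions.

**Step 4**
Reactants: 6 3,4-dimethoxybenzoyl chloride
Product: 7 N,3,4-trimethoxy-N-methylbenzamide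
Conditions: MeNH(OMe)·HCl, K2CO3, EtOAc/H2O, 0 °C → rt
Reagents that add atoms: N,O-dimethylhydroxylamine hydrochloride, CNOC.Cl
Why: Schotten–Baumann amidation of an acid chloride should give the N-methoxy-N-methylamide cleanly; this acyl donor lets the aryl–carbonyl bond be made at the ketone oxidation level, so no carbinol oxidation is needed.

**Step 5**
Reactants: 5 2-(benzyloxy)-1,5-dimethoxy-3-(methoxymethoxy)benzene; 7 N,3,4-trimethoxy-N-methylbenzamide
Product: 10 [3-(benzyloxy)-2-hydroxy-4,6-dimethoxyphenyl](3,4-dimethoxyphenyl)methanone, via aryllithium 8 (not isolated), via MOM ketone 9 (not isolated)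
Conditions: n-BuLi (1.1 equiv), Et2O, 0 °C → rt; 7 in THF, −78 °C → rt; then 3 M aq HCl, MeOH, 50 °C
Reagents that add atoms: none
Why: Directed ortho-metalation in weakly coordinating Et2O, where n-BuLi pre-complexed to the acetal oxygens of OMOM (a stronger director than OMe) should remove the ring proton flanked by OMOM and OMe rather than the one between the two OMe groups or the benzylic CH2; aryllithium 8 is acylated once only by N-methoxy-N-methylamide 7, ketone 9 is released on the acid quench, and warm methanolic HCl then cleaves the MOM acetal while the benzyl and methyl ethers persist.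

**Step 6**
Reactants: 10 [3-(benzyloxy)-2-hydroxy-4,6-dimethoxyphenyl](3,4-dimethoxyphenyl)methanone; 11 (triphenylphosphoranylidene)ketene
Product: 13 8-(benzyloxy)-4-(3,4-dimethoxyphenyl)-5,7-dimethoxy-2H-chromen-2-one, via ester ylide 12 (not isolated)
Conditions: 11 (1.5 equiv), toluene, 110 °C, Ar
Reagents that add atoms: none
Why: The 2-OH of 10 adds across the ylidic C=C of the cumulene 11, forming O1–C2 and the ester-stabilised ylide 12, whose ylidic carbon then attacks the adjacent diaryl ketone and expels Ph3PO in an intramolecular Wittig olefination that creates C3=C4. The closest known reaction type is the one-pot acylation–Wittig annulation of ortho-hydroxyaryl aldehydes and ketones with this reagent, which gives coumarins and is established for 2-hydroxyacetophenones and 2-hydroxybenzophenones. Pyranone ring B closes in a 6-exo-trig mode (ylide carbon C3 onto ketone carbon C4, carbonyl oxygen outside the forming ring). No stereocentre is formed, and the only geometric element, C2 and C4a cis across C3=C4, is imposed by the O1 tether. The step needs acylation at one oxygen only and olefination of a hindered, electron-rich ketone: O8 is benzylated so that O1–H is the sole acidic site, 11 does not olefinate ketones by itself, and the intramolecular delivery together with formation of the conjugated 2-pyranone should drive the closure at 110 °C.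

**Step 7**
Reactants: 13 8-(benzyloxy)-4-(3,4-dimethoxyphenyl)-5,7-dimethoxy-2H-chromen-2-one
Product: 14 8-hydroxy-4-(3,4-dimethoxyphenyl)-5,7-dimethoxy-2H-chromen-2-one (8-hydroxy-5,7,3',4'-tetramethoxy-4-phenylcoumarin)
Conditions: H2 (1 atm), 10% Pd/C, EtOAc, rt
Reagents that add atoms: none
Why: Catalytic hydrogenolysis of the aryl benzyl ether over palladium on carbon at 1 atm should be much faster than hydrogenation of the trisubstituted, aryl-conjugated C3=C4 bond, so the 8-OH is freed with the lactone and the four methyl ethers untouched.

**Compound list**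
1 | 2-hydroxy-4,6-dimethoxybenzaldehyde | COc1cc(O)c(C=O)c(OC)c1 | starting material
2 | 2,4-dimethoxy-6-(methoxymethoxy)benzaldehyde | COCOc1cc(OC)cc(OC)c1C=O | intermediate
3 | 2,4-dimethoxy-6-(methoxymethoxy)phenyl formate | COCOc1cc(OC)cc(OC)c1OC=O | intermediate
4 | 2,4-dimethoxy-6-(methoxymethoxy)phenol | COCOc1cc(OC)cc(OC)c1O | intermediate
5 | 2-(benzyloxy)-1,5-dimethoxy-3-(methoxymethoxy)benzene | COCOc1cc(OC)cc(OC)c1OCc1ccccc1 | intermediate
6 | 3,4-dimethoxybenzoyl chloride | COc1ccc(C(Cl)=O)cc1OC | starting material
7 | N,3,4-trimethoxy-N-methylbenzamide | COc1ccc(C(=O)N(C)OC)cc1OC | intermediate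
8 | [3-(benzyloxy)-4,6-dimethoxy-2-(methoxymethoxy)phenyl]lithium | [Li]c1c(OCOC)c(OCc2ccccc2)c(OC)cc1OC | intermediate
9 | [3-(benzyloxy)-4,6-dimethoxy-2-(methoxymethoxy)phenyl](3,4-dimethoxyphenyl)methanone | COCOc1c(OCc2ccccc2)c(OC)cc(OC)c1C(=O)c1ccc(OC)c(OC)c1 | intermediate
10 | [3-(benzyloxy)-2-hydroxy-4,6-dimethoxyphenyl](3,4-dimethoxyphenyl)methanone | COc1ccc(C(=O)c2c(OC)cc(OC)c(OCc3ccccc3)c2O)cc1OC | intermediate
11 | (triphenylphosphoranylidene)ketene | O=C=C=P(c1ccccc1)(c1ccccc1)c1ccccc1 | starting material
12 | 2-(benzyloxy)-6-(3,4-dimethoxybenzoyl)-3,5-dimethoxyphenyl (triphenyl-λ5-phosphanylidene)acetate | COc1ccc(C(=O)c2c(OC)cc(OC)c(OCc3ccccc3)c2OC(=O)C=P(c4ccccc4)(c4ccccc4)c4ccccc4)cc1OC | intermediate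
13 | 8-(benzyloxy)-4-(3,4-dimethoxyphenyl)-5,7-dimethoxy-2H-chromen-2-one | COc1ccc(-c2cc(=O)oc3c(OCc4ccccc4)c(OC)cc(OC)c23)cc1OC | intermediate
14 | 8-hydroxy-4-(3,4-dimethoxyphenyl)-5,7-dimethoxy-2H-chromen-2-one | COc1ccc(-c2cc(=O)oc3c(O)c(OC)cc(OC)c23)cc1OC | target

Total step count: 7. Longest linear sequence: 6 steps (steps 1, 2, 3, 5, 6, 7).

**Steps most likely to fail**

Step 6. The closure may stall at the ester ylide because the ketone is flanked by two ortho substituents and deactivated by two electron-rich rings, and prolonged heating may consume the reagent by oligomerisation or adventitious hydrolysis. The fallback sets out from 10 and returns at 13 by an intramolecular Horner–Wadsworth–Emmons reaction, which uses a more nucleophilic phosphonate carbanion. The phenol of 10 would be esterified with (diethoxyphosphoryl)acetyl chloride (made from the acid and oxalyl chloride; Et3N, CH2Cl2, 0 °C) to give 2-(benzyloxy)-6-(3,4-dimethoxybenzoyl)-3,5-dimethoxyphenyl (diethoxyphosphoryl)acetate F1. Treatment of this ester with NaH in THF (0 °C → reflux) should close ring B and give 13.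

Step 5. Metalation may lose regiocontrol, either by deprotonation between the two methoxy groups or at the benzylic CH2 with subsequent [1,2]-shift, and the hindered aryllithium may acylate incompletely. The fallback sets out from 5 and returns at 10, fixing the regiochemistry by a phenoxide-directed formylation. The MOM acetal of 5 would be cleaved (HCl, MeOH, 40 °C) to 2-(benzyloxy)-3,5-dimethoxyphenol F2. Magnesium-mediated ortho-formylation (MgCl2, Et3N, paraformaldehyde, MeCN, reflux) delivers formaldehyde through the magnesium phenoxide and can therefore react only at the single free ortho position, giving 3-(benzyloxy)-2-hydroxy-4,6-dimethoxybenzaldehyde F3. Addition of 3,4-dimethoxyphenylmagnesium bromide (2.2 equiv, THF, 0 °C) would give the racemic carbinol 2-(benzyloxy)-6-[(3,4-dimethoxyphenyl)(hydroxy)methyl]-3,5-dimethoxyphenol F4, and MnO2 in CH2Cl2 should oxidise this doubly benzylic alcohol to ketone 10.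

Step 7. Hydrogenolysis may be accompanied by over-reduction of C3=C4 to the dihydrocoumarin, or be slowed by catalyst poisoning from phosphorus residues of step 6. The fallback sets out from 13 and ends at 14 without hydrogen: BCl3 with pentamethylbenzene as cation scavenger in CH2Cl2 at −78 °C, quenched cold with MeOH, should cleave the benzyl ether by a Lewis-acid pathway while the methyl ethers and the alkene are left alone; no new compound arises on this way (F0).

**Further compounds**
F1 | step 6 | 2-(benzyloxy)-6-(3,4-dimethoxybenzoyl)-3,5-dimethoxyphenyl (diethoxyphosphoryl)acetate | CCOP(=O)(OCC)CC(=O)Oc1c(OCc2ccccc2)c(OC)cc(OC)c1C(=O)c1ccc(OC)c(OC)c1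
F2 | step 5 | 2-(benzyloxy)-3,5-dimethoxyphenol | COc1cc(O)c(OCc2ccccc2)c(OC)c1
F3 | step 5 | 3-(benzyloxy)-2-hydroxy-4,6-dimethoxybenzaldehyde | COc1cc(OC)c(OCc2ccccc2)c(O)c1C=O
F4 | step 5 | 2-(benzyloxy)-6-[(3,4-dimethoxyphenyl)(hydroxy)methyl]-3,5-dimethoxyphenol (racemic) | COc1ccc(C(O)c2c(OC)cc(OC)c(OCc3ccccc3)c2O)cc1OC
F0 | step 7 | none | none
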